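**Plan**
- Retrosynthetic cuts, in order: the C3–O bond of the ring benzoate (Mitsunobu, inversion), the O–CH3 bond at C2, the two oxirane C–O bonds at C1/C6 (directed epoxidation of C1=C6), the C1′–O ester bond, and last C1–C1′ (Stille). This leads back to (1S,2S)-3-bromocyclohexa-3,5-diene-1,2-diol and (tributylstannyl)methanol.
- Enabling feature: before the oxirane of the 7-oxabicyclo[4.1.0]heptene exists, C1 is an sp2 carbon of the C1=C6–C5=C4 diene. In the microbial cis-dihydrodiol of bromobenzene exactly this carbon carries Br, and the same ring already holds the C2 and C3 oxygens and the C4=C5 bond.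
- Forward: the carbocycle comes from the chiral pool, the side chain is joined to C1 in step 2, the oxirane is closed on C1=C6 in step 4, and the ring benzoate is installed last.
- Stereochemistry: C2 is retained from the diol. C1 and C6 are set syn to the free C2–OH by vanadium-directed epoxidation. C3 is inverted in the final Mitsunobu step, turning the cis-diol of the pool into the trans C2/C3 pair of the target.

Key step: step 2

Remark: ring atoms are numbered C1–C6/O7 as in 7-oxabicyclo[4.1.0]hept-4-ene, the exocyclic CH2 is called C1′, and TDS stands for dimethyl(2,3-dimethylbutan-2-yl)silyl (thexyldimethylsilyl). Compound 1 is taken as the commercial (1S,2S) metabolite.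

**Step 1**
Reactants: 1 (1S,2S)-3-bromocyclohexa-3,5-diene-1,2-diol
Product: 2 (1S,6S)-2-bromo-6-(TDS-oxy)cyclohexa-2,4-dien-1-ol
Conditions: TDSCl, imidazole, DMF, −10 °C
Reagents that add atoms: chloro(dimethyl)thexylsilane (TDSCl), CC(C)C(C)(C)[Si](C)(C)Cl
Why: Regioselective silyl ether formation with a bulky chlorosilane should occur at the hydroxyl remote from bromine (the future C3–OH), because the other hydroxyl is flanked by the bromine-bearing sp2 carbon; no stereocentre is touched.

**Step 2**
Reactants: 2 (1S,6S)-2-bromo-6-(TDS-oxy)cyclohexa-2,4-dien-1-ol, 3 (tributylstannyl)methanol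
Product: 4 (1R,6S)-2-(hydroxymethyl)-6-(TDS-oxy)cyclohexa-2,4-dien-1-ol
Conditions: Pd(PPh3)4 (5 mol %), 1,4-dioxane, 80 °C
Reagents that add atoms: none
Why: Migita–Kosugi–Stille cross-coupling: Pd(0) inserts into the vinylic C1–Br bond, the hydroxymethyl group is transferred from tin in preference to butyl because the α-oxygen assists transmetalation, and reductive elimination forms the C1–C1′ bond. The closest known reaction type is the palladium-catalysed hydroxymethylation of aryl and alkenyl bromides and triflates with (tributylstannyl)methanol. No ring is closed and no stereocentre is created; C2 and C3 are spectators and keep the configuration of the chiral pool (the descriptor at C2 changes from S to R only because the CIP priorities change). The step needs site selectivity, which the single C–Br bond secures, group-transfer selectivity (CH2OH over n-Bu), and survival of the heat- and acid-sensitive dienol, which the neutral, base-free conditions and moderate temperature should allow; the free C2–OH is tolerated by the stannane. The product carries an allylic CH2OH on C1, so that C1=C6 is a trisubstituted alkene flanked by the C2 hydroxyl, which is the arrangement the directed epoxidation in step 4 requires.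

**Step 3**
Reactants: 4 (1R,6S)-2-(hydroxymethyl)-6-(TDS-oxy)cyclohexa-2,4-dien-1-ol
Product: 5 [(5S,6R)-6-hydroxy-5-(TDS-oxy)cyclohexa-1,3-dien-1-yl]methyl benzoate
Conditions: BzCl (1.05 equiv), pyridine, CH2Cl2, −40 to −20 °C
Reagents that add atoms: benzoyl chloride, O=C(Cl)c1ccccc1
Why: Chemoselective esterification with one equivalent of acid chloride at low temperature should acylate the primary allylic C1′–OH and leave the hindered secondary C2–OH free as the directing group for step 4.

**Step 4**
Reactants: 5 [(5S,6R)-6-hydroxy-5-(TDS-oxy)cyclohexa-1,3-dien-1-yl]methyl benzoate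
Product: 6 [(1S,2S,3S,6R)-2-hydroxy-3-(TDS-oxy)-7-oxabicyclo[4.1.0]hept-4-en-1-yl]methyl benzoate
Conditions: VO(acac)2 (5 mol %), t-BuOOH, CH2Cl2, 0 °C
Reagents that add atoms: tert-butyl hydroperoxide, CC(C)(C)OO
Why: Vanadium-catalysed hydroxyl-directed epoxidation (Sharpless–Michaelson type) delivers oxygen from the vanadate ester of C2–OH to the allylic C1=C6 bond on the face of that hydroxyl, which sets C1 and C6 syn to C2–O and should leave the non-allylic C4=C5 bond untouched.

**Step 5**
Reactants: 6 [(1S,2S,3S,6R)-2-hydroxy-3-(TDS-oxy)-7-oxabicyclo[4.1.0]hept-4-en-1-yl]methyl benzoate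
Product: 7 [(1R,2S,3S,6R)-2-methoxy-3-(TDS-oxy)-7-oxabicyclo[4.1.0]hept-4-en-1-yl]methyl benzoate
Conditions: Me3OBF4, 1,8-bis(dimethylamino)naphthalene, 4 Å MS, CH2Cl2, 0 °C to rt
Reagents that add atoms: trimethyloxonium tetrafluoroborate, C[O+](C)C.F[B-](F)(F)F
Why: O-Methylation with Meerwein's salt buffered by proton sponge alkylates the C2 hydroxyl without forming an alkoxide, so silyl or benzoyl migration should be avoided and C2 keeps its configuration.

**Step 6**
Reactants: 7 [(1R,2S,3S,6R)-2-methoxy-3-(TDS-oxy)-7-oxabicyclo[4.1.0]hept-4-en-1-yl]methyl benzoate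
Product: 8 [(1R,2S,3S,6R)-3-hydroxy-2-methoxy-7-oxabicyclo[4.1.0]hept-4-en-1-yl]methyl benzoate
Conditions: TBAF, AcOH, THF, 0 °C
Reagents that add atoms: none
Why: Fluoride-mediated desilylation buffered with acetic acid should free the allylic C3–OH while the benzoate and the vinyl oxirane survive the near-neutral medium.

**Step 7**
Reactants: 8 [(1R,2S,3S,6R)-3-hydroxy-2-methoxy-7-oxabicyclo[4.1.0]hept-4-en-1-yl]methyl benzoate
Product: 9 (1R,2S,3R,6R)-1-[(benzoyloxy)methyl]-2-methoxy-7-oxabicyclo[4.1.0]hept-4-en-3-yl benzoate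
Conditions: PhCO2H, PPh3, DIAD, toluene, 0 °C to rt
Reagents that add atoms: benzoic acid, O=C(O)c1ccccc1
Why: Mitsunobu esterification activates the allylic C3–OH as an alkoxyphosphonium ion that benzoate displaces by SN2 with inversion, which converts the cis C2/C3 relationship of the chiral pool into the trans relationship of the target.

**Compound list**
1 | (1S,2S)-3-bromocyclohexa-3,5-diene-1,2-diol | O[C@H]1[C@@H](O)C=CC=C1Br | starting material
2 | (1S,6S)-2-bromo-6-(TDS-oxy)cyclohexa-2,4-dien-1-ol | O[C@H]1[C@@H](O[Si](C)(C)C(C)(C)C(C)C)C=CC=C1Br | intermediate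
3 | (tributylstannyl)methanol | OC[Sn](CCCC)(CCCC)CCCC | starting material
4 | (1R,6S)-2-(hydroxymethyl)-6-(TDS-oxy)cyclohexa-2,4-dien-1-ol | O[C@H]1[C@@H](O[Si](C)(C)C(C)(C)C(C)C)C=CC=C1CO | intermediate
5 | [(5S,6R)-6-hydroxy-5-(TDS-oxy)cyclohexa-1,3-dien-1-yl]methyl benzoate | O[C@H]1[C@@H](O[Si](C)(C)C(C)(C)C(C)C)C=CC=C1COC(=O)c1ccccc1 | intermediate
6 | [(1S,2S,3S,6R)-2-hydroxy-3-(TDS-oxy)-7-oxabicyclo[4.1.0]hept-4-en-1-yl]methyl benzoate (oxirane O, C2–OH and C3–OTDS on one face) | O[C@H]1[C@@H](O[Si](C)(C)C(C)(C)C(C)C)C=C[C@H]2O[C@]21COC(=O)c1ccccc1 | intermediate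
7 | [(1R,2S,3S,6R)-2-methoxy-3-(TDS-oxy)-7-oxabicyclo[4.1.0]hept-4-en-1-yl]methyl benzoate | CO[C@H]1[C@@H](O[Si](C)(C)C(C)(C)C(C)C)C=C[C@H]2O[C@]21COC(=O)c1ccccc1 | intermediate
8 | [(1R,2S,3S,6R)-3-hydroxy-2-methoxy-7-oxabicyclo[4.1.0]hept-4-en-1-yl]methyl benzoate | CO[C@H]1[C@@H](O)C=C[C@H]2O[C@]21COC(=O)c1ccccc1 | intermediate
9 | (1R,2S,3R,6R)-1-[(benzoyloxy)methyl]-2-methoxy-7-oxabicyclo[4.1.0]hept-4-en-3-yl benzoate | CO[C@H]1[C@H](OC(=O)c2ccccc2)C=C[C@H]2O[C@]21COC(=O)c1ccccc1 | target

**Step count and risks**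
Total steps: 7. Longest linear sequence: 7 (fully linear from 1).

Steps most likely to fail:

1. Step 5 (O-methylation). The oxonium salt may alkylate the oxirane oxygen and open the vinyl epoxide, or etherification of the hindered C2 hydroxyl may stall. The fallback moves the methylation to an ester-free series and uses the alkoxide; it sets out from 4 and returns at 9.
   - Silylation of the primary hydroxyl of 4 (TBSCl, imidazole, CH2Cl2, 0 °C) would give (1R,6S)-2-{[(tert-butyldimethylsilyl)oxy]methyl}-6-(TDS-oxy)cyclohexa-2,4-dien-1-ol F2.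
   - The same vanadium-directed epoxidation would give (1S,2S,3S,6R)-1-{[(tert-butyldimethylsilyl)oxy]methyl}-3-(TDS-oxy)-7-oxabicyclo[4.1.0]hept-4-en-2-ol F3.
   - With no ester present, methylation through the alkoxide (NaH, MeI, THF, 0 °C) would give tert-butyl{[(1R,2S,3S,6R)-2-methoxy-3-(TDS-oxy)-7-oxabicyclo[4.1.0]hept-4-en-1-yl]methoxy}dimethylsilane F4. A Payne shift is excluded because C2–O and the oxirane oxygen are cis.
   - TBAF would remove both silyl groups to give (1R,2S,3S,6R)-1-(hydroxymethyl)-2-methoxy-7-oxabicyclo[4.1.0]hept-4-en-3-ol F5.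
   - A double Mitsunobu reaction with benzoic acid (PPh3, DIAD) would esterify C1′–OH and invert C3 in one operation, arriving at 9.

2. Step 4 (directed epoxidation). The Lewis-acidic vanadium system may dehydrate the dienol to an arene or oxidise the C4=C5 bond. The fallback replaces substrate direction by reagent control one step earlier; it sets out from 4 and returns at 6.
   - Katsuki–Sharpless epoxidation of the primary allylic alcohol of 4 (Ti(OiPr)4, D-(−)-diethyl tartrate, t-BuOOH, 4 Å MS, CH2Cl2, −20 °C) would give (1S,2S,3S,6R)-1-(hydroxymethyl)-3-(TDS-oxy)-7-oxabicyclo[4.1.0]hept-4-en-2-ol F1. This tartrate enantiomer is the one expected to deliver oxygen to the face of the C2 hydroxyl.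
   - Benzoylation of the primary hydroxyl as in step 3 would give 6.

3. Step 7 (Mitsunobu inversion). The allylic alkoxyphosphonium ion may be captured in the SN2′ sense at C5 or eliminate instead of undergoing direct displacement at C3.

**Further compounds**
F1 | step 4 | (1S,2S,3S,6R)-1-(hydroxymethyl)-3-(TDS-oxy)-7-oxabicyclo[4.1.0]hept-4-en-2-ol | O[C@H]1[C@@H](O[Si](C)(C)C(C)(C)C(C)C)C=C[C@H]2O[C@]21CO
F2 | step 5 | (1R,6S)-2-{[(tert-butyldimethylsilyl)oxy]methyl}-6-(TDS-oxy)cyclohexa-2,4-dien-1-ol | O[C@H]1[C@@H](O[Si](C)(C)C(C)(C)C(C)C)C=CC=C1CO[Si](C)(C)C(C)(C)C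
F3 | step 5 | (1S,2S,3S,6R)-1-{[(tert-butyldimethylsilyl)oxy]methyl}-3-(TDS-oxy)-7-oxabicyclo[4.1.0]hept-4-en-2-ol | O[C@H]1[C@@H](O[Si](C)(C)C(C)(C)C(C)C)C=C[C@H]2O[C@]21CO[Si](C)(C)C(C)(C)C
F4 | step 5 | tert-butyl{[(1R,2S,3S,6R)-2-methoxy-3-(TDS-oxy)-7-oxabicyclo[4.1.0]hept-4-en-1-yl]methoxy}dimethylsilane | CO[C@H]1[C@@H](O[Si](C)(C)C(C)(C)C(C)C)C=C[C@H]2O[C@]21CO[Si](C)(C)C(C)(C)C
F5 | step 5 | (1R,2S,3S,6R)-1-(hydroxymethyl)-2-methoxy-7-oxabicyclo[4.1.0]hept-4-en-3-ol | CO[C@H]1[C@@H](O)C=C[C@H]2O[C@]21CO
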